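The equivalent is my unit here: in this flask I reckon each equivalent of product at 2 of nucleophile, one attacked and one protonated by the acid set free, because the protonation constant times the starting nucleophile is 36.

electrophile 0.30 M; nucleophile 3.00 equiv; gas 78 mM (held); time 3.0 min

    acid set free + free base ⇌ salt of the base (K1 = 6020 M⁻¹, k1 = 24.4 M⁻¹ min⁻¹)
    electrophile + nucleophile → acid set free + product (k2 = 1.80 M⁻¹ min⁻¹)
    gas ⇌ free base, rate k3*(csat - [free base]) (k3 = 0.281 min⁻¹, csat = 78 mM)
    nucleophile + acid set free ⇌ protonated nucleophile, settled at all times (K4 = 39.7 M⁻¹)

* amount of product at 3.0 min, in percent of the electrophile charged
* the change that raises the amount of product at 3.0 min, in percent of the electrophile charged most ("none" if none brings more than 2 percentage points) (midnight / winter / spring / none)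
* amount of product at 3.0 min, in percent of the electrophile charged, after midnight

- midnight: doubling the saturation concentration of gas, all else as stated
- winter: doubling the amount of nucleophile, all else as stated
- spring: doubling the transfer coefficient of step 3, all else as stated

At that price c(nucleophile) − 2 c(electrophile) stays at 0.300 M, which keeps the electrophile the limiting reagent, and I fold the givens into one number:

N = 1.80 M⁻¹ min⁻¹ × 0.300 M × 3.0 min = 1.62

N is the count of e-foldings that the ratio c(nucleophile)/c(electrophile) makes in the run. The ratio starts at 3.00 and is multiplied by e^N, here 5.05, so I reckon:

electrophile left 7.60%, product 92.4%

One number is not enough, though: the charge ratio stands beside it, and N ignores the gas, which can deliver by 3.0 min up to 21.9% of the electrophile charged into a solution kept empty. So I expect slightly more product. Winter lifts N to 6.48 and leaves 0.102% of the electrophile, a gain of 7.5 percentage points. Midnight and spring leave N unchanged, so I choose winter.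

The forecast differs: 97.6%, 97.8% after midnight, and best none, holding that “the excess stays free”.

The simulation gives 93.0%, 93.2% after midnight, and best winter, worth 6.9 points against 0.19 points for midnight and 0.13 points for spring.

Up to 3.0 min this flask turns over 93.0% of the electrophile charged by attack and the equivalent of 6.40% by net capture of acid on free base. Protonated nucleophile then stands at 0.244 M beside 0.0192 M of salt of the base.

In the neighbour flask, the same recipe read at 80 s, N is 0.720, which gives 76.0% product. The simulation gives 76.4%.

(The constants stand for no real mixture; the rest is arithmetic.)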